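Watch the dissolved substrate in this flask, and read everything as fractions of the solid substrate charged.

    solid substrate ⇌ dissolved substrate, rate k1*(cs1 - [dissolved substrate]) while solid is left; crystals form when [dissolved substrate] > cs1 (cs1 = 0.13 M, k1 = 0.90 s⁻¹)
    dissolved substrate + reagent → target (k2 = 0.56 M⁻¹ s⁻¹)
    solid product ⇌ target, rate k3*(cs3 - [target]) while solid is left; crystals form when [target] > cs3 (cs3 = 0.057 M, k3 = 11 s⁻¹)
    reagent ⇌ dormant form (K4 = 0.28, k4 = 0.18 s⁻¹)
    solid substrate + target → side product (k5 = 0.61 M⁻¹ s⁻¹)

solid substrate 0.20 M; reagent 1.50 equiv; time 20 s

- percentages count the solid substrate that a species holds: one side product counts as two
- target is meant together with its solid product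
- solid, in amounts per volume of the solution: solid substrate, solid product
- at the start none of the solid substrate is in solution
- run time (flask): 20 s

- amount of target and solid product together at 20 s, in percent of the solid substrate charged
- the change that raises the amount of target and solid product together at 20 s, in percent of the solid substrate charged most ("none" if none brings more than 2 percentage points) (epsilon / alpha / gamma / theta / none)
- amount of target and solid product together at 20 s, in percent of the solid substrate charged, after epsilon

- epsilon: doubling the dissolution coefficient of step 1, all else as stated
- alpha: doubling the solubility in step 3, all else as stated
- gamma: doubling the amount of reagent, all else as stated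
- theta: doubling the dissolution coefficient of step 3, all else as stated

**Pair time.** I took the share 78.1% of the reagent pool as free. That gave me the pair time 11.4 s, the second-order half-life of equal pools of dissolved substrate and reagent, each starting at the charge of solid substrate with that free share applied. Step 4 relaxes in 0.842 s, faster than the pair time, so the fixed share was fair.

**Zero point.** Equal pools, dissolved from the start, left 36.3% unreacted by my reckoning at 20 s. The reagent excess 0.500 improved on that. The ratio u/(u+e), with u the unreacted fraction, decays exponentially at e over the pair time. It reached 0.278, so u was 19.2%.

**Weak link.** That start was false, since the charge begins as solid and saturation stands at 65.0% of it. Filling has a half-life of 0.770 s, less than the pair time, so I held the dissolved substrate at 56.7% while solid lasted, which I reckoned was until about 6.79 s. Restarting the ratio there gave 0.298, so u was 21.2%. I reckoned the loss to step 5 at about 5.17%, which left 73.6% for y.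

**The changes.** The same chain gave, after epsilon, a level of 60.6%, solid lasting 5.71 s, and 75.7%. After gamma, with excess 2.00, level 50.3% and solid lasting 4.10 s, it gave 93.4%. Alpha and theta act on step 3, which passes target between two forms counted together, so I expected no gain from them.

**The result.** The forecast stood at 73%, gamma and 76.5%, starting from “Treat the dissolved substrate as near its quasi-steady level.” The flask gave 73.8%, with gamma best at 19 percentage points, and 76.1% after epsilon. At 20.0 s this flask still held 21.6% as dissolved substrate. Carrying that reading forward on the pair time to 30 s gave a ratio of 0.195, hence 12.1% unreacted. The flask left until 30 s held 11.9% as dissolved substrate.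

The constants used here belong to no real substance; no experiment stands behind them.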